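Rings: A = 4-hydroxy-2-methoxyphenyl, B = 4-hydroxyphenyl on the stereocentre, C = 2,4-dihydroxyphenyl, D = 4-hydroxybenzoyl. Enabling feature: the lone stereocentre is a benzylic CH bonded to C1 of ring B (para to the ring B hydroxyl) and to C5 of ring C (ortho to the C4-OH, para to the C2-OH). This is the imprint of a ring B para-quinone methide whose exocyclic carbon was captured by the most electron-rich carbon of a resorcinol.
Cuts: first the CH–C5(ring C) bond, which divides the target into two C6-C3-C6 halves; then the CH2–CH2 bond of each three-carbon chain, traced back to the C=C of a chalcone.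
Forward: no ring is built and all four benzene rings are purchased. Each half comes from one Claisen–Schmidt condensation, one pivaloylation and one hydrogenation; the A/B half is then reduced to its carbinol, and the halves are joined in the penultimate step.
Protection: only the three hydroxyls that take part in the union (ring B OH and both ring C OH) are free at that stage. The spectator phenols of rings A and D are pivalates and leave together in the last step.
Stereochemistry: created once, in the union, by a chiral phosphoric acid acting on the flat methide, so a racemic carbinol suffices; the final step does not touch the centre.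

Key step: step 8

Assumption: the sense of induction of the binaphthyl phosphoric acid on an alkyl-substituted methide cannot be read from analogy, so whichever of the two equally available enantiomers of the acid delivers the drawn configuration is used.

Step 1
Reactants: 1 4-hydroxy-2-methoxybenzaldehyde; 2 1-[4-(benzyloxy)phenyl]ethan-1-one
Product: 3 (E)-1-[4-(benzyloxy)phenyl]-3-(4-hydroxy-2-methoxyphenyl)prop-2-en-1-one
Conditions: dry HCl in abs. EtOH (ca. 3 M), 0 °C to rt
Reagents that add atoms: none
Why: Acid-mediated Claisen–Schmidt condensation, in which the enol of 2 adds to the protonated aldehyde and the para hydroxyl and ortho methoxy groups of ring A assist loss of water to the (E)-enone, whereas base would convert 1 into an unreactive phenoxide; the aryl benzyl ether tolerates ethanolic HCl at room temperature.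

Step 2
Reactants: 3 (E)-1-[4-(benzyloxy)phenyl]-3-(4-hydroxy-2-methoxyphenyl)prop-2-en-1-one
Product: 4 4-{(E)-3-[4-(benzyloxy)phenyl]-3-oxoprop-1-en-1-yl}-3-methoxyphenyl pivalate
Conditions: pivaloyl chloride, Et3N, 4-(dimethylamino)pyridine (5 mol %), CH2Cl2, 0 °C to rt
Reagents that add atoms: pivaloyl chloride, CC(C)(C)C(=O)Cl
Why: Nucleophile-catalysed O-acylation of the only free phenol; the hindered aryl ester is chosen because it should survive hydrogenation, borohydride and the acid of step 8 while it lowers the nucleophilicity of ring A.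

Step 3
Reactants: 4 4-{(E)-3-[4-(benzyloxy)phenyl]-3-oxoprop-1-en-1-yl}-3-methoxyphenyl pivalate
Product: 5 4-[3-(4-hydroxyphenyl)-3-oxopropyl]-3-methoxyphenyl pivalate
Conditions: H2 (1 atm), Pd/C (10 wt % Pd), EtOAc, rt, stopped after uptake of two equivalents
Reagents that add atoms: none
Why: Heterogeneous catalytic hydrogenation saturates the enone C=C and hydrogenolyses the aryl benzyl ether in one operation, while the pivalate is inert and the ketone, which becomes an electron-rich para-hydroxyaryl ketone, is slow to reduce in a neutral aprotic solvent.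

Step 4
Reactants: 5 4-[3-(4-hydroxyphenyl)-3-oxopropyl]-3-methoxyphenyl pivalate
Product: 6 rac-4-[3-hydroxy-3-(4-hydroxyphenyl)propyl]-3-methoxyphenyl pivalate
Conditions: NaBH4 (2.5 equiv), THF–EtOH (4:1), 0 °C to rt; sat. aq. NH4Cl, neutral work-up, used promptly
Reagents that add atoms: none
Why: Borohydride reduction of an aryl ketone, to which the hindered aryl pivalate is inert; no stereocontrol is needed because this centre is erased in step 8, and the neutral work-up avoids premature ionisation of the para-hydroxybenzylic alcohol.

Step 5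
Reactants: 7 2,4-bis(benzyloxy)benzaldehyde; 8 1-(4-hydroxyphenyl)ethan-1-one
Product: 9 (E)-3-[2,4-bis(benzyloxy)phenyl]-1-(4-hydroxyphenyl)prop-2-en-1-one
Conditions: KOH (50 % aq., excess), EtOH–THF, rt; then 2 M HCl to pH 4
Reagents that add atoms: none
Why: Base-mediated Claisen–Schmidt condensation, the standard entry to 4'-hydroxychalcones, in which excess hydroxide forms the phenoxide enolate of 8, this adds to the non-enolisable aldehyde 7, and E1cB loss of water gives the (E)-enone.

Step 6
Reactants: 9 (E)-3-[2,4-bis(benzyloxy)phenyl]-1-(4-hydroxyphenyl)prop-2-en-1-one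
Product: 10 4-{(E)-3-[2,4-bis(benzyloxy)phenyl]prop-2-enoyl}phenyl pivalate
Conditions: pivaloyl chloride, Et3N, 4-(dimethylamino)pyridine (5 mol %), CH2Cl2, 0 °C to rt
Reagents that add atoms: pivaloyl chloride, CC(C)(C)C(=O)Cl
Why: Nucleophile-catalysed O-acylation of the single free phenol masks the acidic ring D hydroxyl, which would otherwise compete for the catalyst in step 8 and make the nucleophile poorly soluble in nonpolar media.

Step 7
Reactants: 10 4-{(E)-3-[2,4-bis(benzyloxy)phenyl]prop-2-enoyl}phenyl pivalate
Product: 11 4-[3-(2,4-dihydroxyphenyl)propanoyl]phenyl pivalate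
Conditions: H2 (1 atm), Pd/C (10 wt % Pd), EtOAc, rt, stopped after uptake of three equivalents
Reagents that add atoms: none
Why: Heterogeneous catalytic hydrogenation saturates the alkene and removes both aryl benzyl ethers faster than it attacks the aryl ketone in neutral ethyl acetate, a standard chalcone to dihydrochalcone conversion, and the pivalate is untouched.

Step 8
Reactants: 6 rac-4-[3-hydroxy-3-(4-hydroxyphenyl)propyl]-3-methoxyphenyl pivalate; 11 4-[3-(2,4-dihydroxyphenyl)propanoyl]phenyl pivalate
Product: 13 4-[(3R)-3-{2,4-dihydroxy-5-[3-oxo-3-(4-pivaloyloxyphenyl)propyl]phenyl}-3-(4-hydroxyphenyl)propyl]-3-methoxyphenyl pivalate, via para-quinone methide 12 (not isolated)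
Conditions: 11 (1.5 equiv), 3,3'-bis(2,4,6-triisopropylphenyl)-1,1'-binaphthalene-2,2'-diyl hydrogen phosphate (10 mol %, enantiomer chosen for the 3R configuration of 13), 4 Å MS, CH2Cl2–PhMe (1:1), 0 °C, 6 added slowly by syringe pump
Reagents that add atoms: none
Why: Proposed new method: the phosphoric acid should ionise either enantiomer of the para-hydroxybenzylic alcohol 6 with loss of water to the same planar para-quinone methide 12, hold its carbonyl oxygen through P–OH and the C4 hydroxyl of ring C of 11 through P=O, and so bring C5 of ring C onto the exocyclic methide carbon (1,6-addition), after which tautomerisation restores rings B and C as phenols. The closest known reaction type is the chiral phosphoric acid catalysed enantioselective Friedel–Crafts 1,6-addition of naphthols, phenols and indoles to para-quinone methides formed in situ from para-hydroxybenzyl alcohols, which is established for aryl-bearing methides, whereas a methide that carries only hydrogen and a primary alkyl chain and a plain resorcinol as carbon nucleophile have not been shown. No ring is closed, only the CH–C5 bond forms. The new stereocentre is controlled solely by the catalyst, whose 2,4,6-triisopropylphenyl groups leave one face of the doubly hydrogen-bonded methide open, and since the configuration of 6 is erased on ionisation the step is stereoconvergent. Site selectivity for C5 rests on its being ortho to one and para to the other free hydroxyl, while C3 is wedged between both hydroxyls and C6 is meta to both. Chemoselectivity rests on the pivalates, which lower the nucleophilicity of ring A and remove the acidic ring D phenol as a competing hydrogen-bond donor, on the fact that the ring A carbon able to close an indane is meta to both ring A oxygens, and on the excess of 11 together with the slow addition of 6, which keeps 12 dilute.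

Step 9
Reactants: 13 4-[(3R)-3-{2,4-dihydroxy-5-[3-oxo-3-(4-pivaloyloxyphenyl)propyl]phenyl}-3-(4-hydroxyphenyl)propyl]-3-methoxyphenyl pivalate
Product: 14 3-{2,4-dihydroxy-5-[(1R)-3-(4-hydroxy-2-methoxyphenyl)-1-(4-hydroxyphenyl)propyl]phenyl}-1-(4-hydroxyphenyl)propan-1-one (CNP0253987.1)
Conditions: K2CO3 (6 equiv), degassed MeOH, Ar, rt; sat. aq. NH4Cl, 0 °C
Reagents that add atoms: none
Why: Carbonate-mediated transesterification of aryl esters releases the ring A and ring D phenols together, while the ketone is untouched, the doubly benzylic C–H of the stereocentre is far too weakly acidic to exchange, and the absence of acid excludes reopening of the methine–aryl bond.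

Compound list
1 | 4-hydroxy-2-methoxybenzaldehyde | COc1cc(O)ccc1C=O | starting material
2 | 1-[4-(benzyloxy)phenyl]ethan-1-one | CC(=O)c1ccc(OCc2ccccc2)cc1 | starting material
3 | (E)-1-[4-(benzyloxy)phenyl]-3-(4-hydroxy-2-methoxyphenyl)prop-2-en-1-one | COc1cc(O)ccc1/C=C/C(=O)c1ccc(OCc2ccccc2)cc1 | intermediate
4 | 4-{(E)-3-[4-(benzyloxy)phenyl]-3-oxoprop-1-en-1-yl}-3-methoxyphenyl pivalate | COc1cc(OC(=O)C(C)(C)C)ccc1/C=C/C(=O)c1ccc(OCc2ccccc2)cc1 | intermediate
5 | 4-[3-(4-hydroxyphenyl)-3-oxopropyl]-3-methoxyphenyl pivalate | COc1cc(OC(=O)C(C)(C)C)ccc1CCC(=O)c1ccc(O)cc1 | intermediate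
6 | rac-4-[3-hydroxy-3-(4-hydroxyphenyl)propyl]-3-methoxyphenyl pivalate (racemate) | COc1cc(OC(=O)C(C)(C)C)ccc1CCC(O)c1ccc(O)cc1 | intermediate
7 | 2,4-bis(benzyloxy)benzaldehyde | O=Cc1ccc(OCc2ccccc2)cc1OCc1ccccc1 | starting material
8 | 1-(4-hydroxyphenyl)ethan-1-one | CC(=O)c1ccc(O)cc1 | starting material
9 | (E)-3-[2,4-bis(benzyloxy)phenyl]-1-(4-hydroxyphenyl)prop-2-en-1-one | O=C(/C=C/c1ccc(OCc2ccccc2)cc1OCc1ccccc1)c1ccc(O)cc1 | intermediate
10 | 4-{(E)-3-[2,4-bis(benzyloxy)phenyl]prop-2-enoyl}phenyl pivalate | O=C(/C=C/c1ccc(OCc2ccccc2)cc1OCc1ccccc1)c1ccc(OC(=O)C(C)(C)C)cc1 | intermediate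
11 | 4-[3-(2,4-dihydroxyphenyl)propanoyl]phenyl pivalate | O=C(CCc1ccc(O)cc1O)c1ccc(OC(=O)C(C)(C)C)cc1 | intermediate
12 | 3-methoxy-4-[3-(4-oxocyclohexa-2,5-dien-1-ylidene)propyl]phenyl pivalate (para-quinone methide, not isolated) | COc1cc(OC(=O)C(C)(C)C)ccc1CCC=C1C=CC(=O)C=C1 | intermediate
13 | 4-[(3R)-3-{2,4-dihydroxy-5-[3-oxo-3-(4-pivaloyloxyphenyl)propyl]phenyl}-3-(4-hydroxyphenyl)propyl]-3-methoxyphenyl pivalate | COc1cc(OC(=O)C(C)(C)C)ccc1CC[C@H](c1ccc(O)cc1)c1cc(CCC(=O)c2ccc(OC(=O)C(C)(C)C)cc2)c(O)cc1O | intermediate
14 | 3-{2,4-dihydroxy-5-[(1R)-3-(4-hydroxy-2-methoxyphenyl)-1-(4-hydroxyphenyl)propyl]phenyl}-1-(4-hydroxyphenyl)propan-1-one | COc1cc(O)ccc1CC[C@H](c1ccc(O)cc1)c1cc(CCC(=O)c2ccc(O)cc2)c(O)cc1O | target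

Total step count: 9. Longest linear sequence: 6 (steps 1, 2, 3, 4, 8, 9).

Steps most likely to fail

**Step 8.**
- Risk: ionisation of a secondary, alkyl-substituted carbinol by a weak acid may be slow. The unhindered methide may be lost through tautomerisation to the alkenylphenol, O-alkylation and oligomerisation. Discrimination between hydrogen and a slim alkyl chain at the methide carbon may give poor facial selectivity.
- Fallback (known chemistry): the stereochemistry is taken from resolution instead of catalysis. Setting out from 6 and 11, a classical Brønsted acid catalysed Friedel–Crafts benzylation of the resorcinol (p-toluenesulfonic acid monohydrate, catalytic, MeCN, rt, 11 in excess) should give the racemic bis-pivalate F1. Acid strength and temperature can be raised freely here because no enantioselectivity is at stake.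
- Preparative HPLC on an amylose tris(3,5-dimethylphenylcarbamate) phase then separates the unwanted (S)-bis-pivalate F2 from the (R)-enantiomer, which is 13, where the route is rejoined. The configuration would be assigned by electronic circular dichroism against calculation.

**Step 7.**
- Risk: over-reduction. Once the C2 hydroxyl of ring C is freed it can add to the ketone, and loss of water followed by hydrogen uptake would consume the carbonyl. Direct reduction of the ester-substituted aryl ketone and hydrogenolysis of the resulting benzylic alcohol would do the same.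
- Fallback: setting out from 10, the two tasks are separated and hydrogen is kept away from the free ortho-hydroxy ketone. Homogeneous hydrogenation over RhCl(PPh3)3 (H2, PhMe–EtOH, rt) saturates enone C=C bonds but leaves aryl ketones and benzyl ethers alone. It should give the saturated bis(benzyl ether) 4-{3-[2,4-bis(benzyloxy)phenyl]propanoyl}phenyl pivalate F3.
- Non-reductive debenzylation with BCl3 and pentamethylbenzene as cation scavenger (CH2Cl2, −78 °C), which spares esters and ketones, then delivers 11, where the route is rejoined.

**Step 1.**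
- Risk: incomplete condensation of the very electron-rich aldehyde, acid-induced loss of the benzyl ether, or oligomerisation of the electron-rich enone.
- Fallback: setting out from 1 and 2 and returning at 4 (3 and step 2 are bypassed), the enone is made by a Wittig olefination under neutral conditions.
- Aldehyde 1 is pivaloylated first (pivaloyl chloride, Et3N, 4-(dimethylamino)pyridine, CH2Cl2) to 4-formyl-3-methoxyphenyl pivalate F4.
- Ketone 2 is brominated (CuBr2, EtOAc–CHCl3, reflux) to 1-[4-(benzyloxy)phenyl]-2-bromoethan-1-one F5.
- With PPh3 (PhMe, rt) this gives {2-[4-(benzyloxy)phenyl]-2-oxoethyl}triphenylphosphonium bromide F6. Aqueous NaOH then gives the stabilised ylide 1-[4-(benzyloxy)phenyl]-2-(triphenyl-λ5-phosphanylidene)ethan-1-one F7.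
- Heating F4 and F7 in toluene should give the (E)-enone 4 directly, since stabilised acyl ylides are (E)-selective and do not disturb aryl esters.

Further compounds
F1 | step 8 | rac-4-[3-{2,4-dihydroxy-5-[3-oxo-3-(4-pivaloyloxyphenyl)propyl]phenyl}-3-(4-hydroxyphenyl)propyl]-3-methoxyphenyl pivalate | COc1cc(OC(=O)C(C)(C)C)ccc1CCC(c1ccc(O)cc1)c1cc(CCC(=O)c2ccc(OC(=O)C(C)(C)C)cc2)c(O)cc1O
F2 | step 8 | 4-[(3S)-3-{2,4-dihydroxy-5-[3-oxo-3-(4-pivaloyloxyphenyl)propyl]phenyl}-3-(4-hydroxyphenyl)propyl]-3-methoxyphenyl pivalate | COc1cc(OC(=O)C(C)(C)C)ccc1CC[C@@H](c1ccc(O)cc1)c1cc(CCC(=O)c2ccc(OC(=O)C(C)(C)C)cc2)c(O)cc1O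
F3 | step 7 | 4-{3-[2,4-bis(benzyloxy)phenyl]propanoyl}phenyl pivalate | O=C(CCc1ccc(OCc2ccccc2)cc1OCc1ccccc1)c1ccc(OC(=O)C(C)(C)C)cc1
F4 | step 1 | 4-formyl-3-methoxyphenyl pivalate | COc1cc(OC(=O)C(C)(C)C)ccc1C=O
F5 | step 1 | 1-[4-(benzyloxy)phenyl]-2-bromoethan-1-one | O=C(CBr)c1ccc(OCc2ccccc2)cc1
F6 | step 1 | {2-[4-(benzyloxy)phenyl]-2-oxoethyl}triphenylphosphonium bromide | [Br-].O=C(C[P+](c1ccccc1)(c1ccccc1)c1ccccc1)c1ccc(OCc2ccccc2)cc1
F7 | step 1 | 1-[4-(benzyloxy)phenyl]-2-(triphenyl-λ5-phosphanylidene)ethan-1-one | O=C(C=P(c1ccccc1)(c1ccccc1)c1ccccc1)c1ccc(OCc2ccccc2)cc1
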